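If, with Z held the same, the part of a charge that fails to stand as L late in a run grows in step with the charge, a smaller run can speak for a larger one.

| flask | X | Z | remark | time |
|---|---|---|---|---|
| ochre | 35 mM | 7 mM (held) | the very flask that is asked about, followed so far |  |
| teal | 23 mM | 7 mM (held) | run made earlier |  |
| flask | 35 mM | 7.0 mM (held) |  | 2.5 h |

- ochre (time / min: L / %, X / %): 2.50: 1.1, 80.2; 6.00: 1.7, 62.4; 12.0: 2.9, 43.8; 30.0: 16.3, 16.0
- teal (time / min: L / %, X / %): 12.0: 4.4, 13.5; 40.0: 31.2, 0.4; 60.0: 44.3, 1.5; 120: 67.6, 0.3

(each reading ± 1 percentage point)

1. amount of L at 2.5 h, in percent of the X charged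
2. concentration of E in solution at 2.5 h, in percent of saturation

- given per volume of solution although it is solid: X
- the numbers in the tables scatter by 1 percentage point (one standard deviation)
- at the start none of Z is in solution
- at the start none of X is in solution
- E is what Z becomes in solution

Teal at 120 min holds 67.6% as L and 0.3% as X, so 32.1% of its charge stands elsewhere, dissolved or lost. Scaled by the charges, 35 mM over 23 mM, that gap becomes 48.8% for ochre: the shortfall number, teal's late share of the charge not standing as L or X, times the ratio of charges.

The scaling is a guess of this reckoning: it supposes that the lost share grows with the charge, while the saturation level of Z stays 7.0 mM in both runs. Read off, ochre stands near 51.2% L at teal's time, and somewhat higher after a further 30.0 min.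

One number is not enough early. At 12.0 min the shortfalls read 18.7 mM in ochre and 18.9 mM in teal, alike in mM and not in share, so the scaling with the charge does not hold there and the number is kept for late readings.

The forecast stands higher than this reckoning, at 74% of L, with E at 93% of saturation, holding that “Gas transfer should easily keep up”.

The flask gives 56.7% of L, with E at 75.2% of saturation.

Z ⇌ E, rate k1*(csat - [E]) (kL = 8.58 × 10⁻⁴ s⁻¹); Q + E → L (k = 0.0974 L mol⁻¹ s⁻¹); X ⇌ Q, rate k3*(cs3 - [Q]) while solid is left; crystals form when [Q] > cs3 (solubility = 26.0 mM, k = 0.00196 s⁻¹); Q + L → D (k = 0.00629 L mol⁻¹ s⁻¹) At 2.50 h D, the product of a consecutive reaction, holds 38.6% of the charge, counted twice per D. The shortfall number 48.8%, read from teal at 120 min, stands against 43.3% not present as L in the flask at 2.5 h, 5.5 percentage points apart. For the neighbour flask with 14 mM of X, the same reckoning gives a shortfall of 19.5%, so about 80.5% L; the computed result is 81.8%.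

(The numbers in the tables are calculated for an exercise; scatter was added.)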